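**Plan**
- Retrosynthetic cuts, in order: the C8 angelate ester; the furanone O–C3 bond (leaving a C10 hydroxyl beside the C1 enone); the lactone O–C6 bond (leaving a C12 acid and a C5=C6 alkene); then C3–C4, with C1–C6 re-formed.
- Enabling feature: after these cuts the carbocycle C1–C10 carries C1(=O)–C2=C3–C4(sp3)–C5=C6, the 2,5-dien-1-one array of an alkynyl oxy-Cope product. Undoing the [3,3] shift leaves a cyclohexane (C1, C6, C7, C8, C9, C10) with ethynyl on C1 and an alkenyl group on C6; this ring plus C14 and C11–C13 is the carbon set of (R)-carvone.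
- Forward order: carvone → C12 chloride → oxygen relayed from C1 to C10 and C8 by two directed epoxidations → acetonide ketone → C6 alkenylation → C1 ethynylation → ring expansion to the ten-membered ring → γ-lactone ring → furanone ring → angelate.
- Stereochemistry: C7 comes from carvone. C10 and C8 are relayed from the cis C1 hydroxyl by hydroxyl-directed epoxidation and trans-diaxial epoxide opening. C4 comes from the E alkene in the chair-like [3,3] transition state. C6 comes from anti iodolactonisation of the Z alkene under allylic-strain control.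

Key step: step 16

Remark (numbering): every intermediate carries the atom numbers of the target (C1 ketone, C2=C3, C4 bearing C15, C5, C6 lactone O–CH, C7, C8 O-angelate, C9, C10 bearing C14, C11=C13, C12 lactone C=O). In the cyclohexane series the ring is C1–C6–C7–C8–C9–C10 and "lower face" means the face that carries the C7 side chain.
Remark (geometry): with ethynyl axial and the alkenyl group equatorial, the chair-like [3,3] transition state can deliver C5=C6 only as the Z alkene, so the ring-expanded product is drawn 2Z,5Z. The 2Z enone geometry assumes protonation of the allenolate from the side of H3; either enone geometry would serve the later furanone closure.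

**Route**

Step 1
Reactants: 1 (R)-carvone
Product: 2 (R)-10-chlorocarvone (C12 chloride)
Conditions: Ca(OCl)2, CO2 (solid), CH2Cl2/H2O, 0 °C
Reagents that add atoms: calcium hypochlorite, [Ca+2].[O-]Cl.[O-]Cl
Why: Hypochlorous acid attacks only the electron-rich 1,1-disubstituted alkene in an ene-type allylic chlorination with double-bond shift, leaving the conjugated enone and the C7 stereocentre untouched.

Step 2
Reactants: 2 (R)-10-chlorocarvone
Product: 3 chloro-cis-carveol (C1–OH on the lower face)
Conditions: NaBH4, CeCl3·7H2O, MeOH, −78 to 0 °C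
Reagents that add atoms: none
Why: Luche reduction adds hydride 1,2 and axially to the half-chair enone with the C7 substituent equatorial, so the C1 hydroxyl ends up cis to that substituent.

Step 3
Reactants: 3 chloro-cis-carveol
Product: 4 C9–C10 epoxy alcohol (epoxide on the lower face)
Conditions: VO(acac)2 (cat.), t-BuOOH, CH2Cl2, 0 °C to rt
Reagents that add atoms: tert-butyl hydroperoxide, CC(C)(C)OO
Why: Vanadium-catalysed hydroxyl-directed epoxidation delivers oxygen to the ring alkene on the face of the C1 hydroxyl, which fixes the C10–O bond cis to the C7 side chain, while the undirected 2-(chloromethyl)vinyl group is left alone.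

Step 4
Reactants: 4 C9–C10 epoxy alcohol
Product: 5 C1 tert-butyldimethylsilyl ether
Conditions: TBSOTf, 2,6-lutidine, CH2Cl2, −78 °C
Reagents that add atoms: tert-butyldimethylsilyl triflate, CC(C)(C)[Si](C)(C)OS(=O)(=O)C(F)(F)F
Why: O-silylation of the secondary alcohol with a silyl triflate and a hindered base is fast at low temperature and blocks C1–OH so that it can neither displace the allylic chloride nor compete later for the acetonide.

Step 5
Reactants: 5 C1 silyl ether
Product: 6 C12 p-methoxybenzyl ether
Conditions: PMBOH, NaH, Bu4NI (cat.), THF/DMF, 0 °C to rt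
Reagents that add atoms: 4-methoxybenzyl alcohol, COc1ccc(CO)cc1
Why: Williamson ether synthesis by SN2 displacement of the primary allylic chloride should outpace attack on the hindered trisubstituted epoxide and puts a base-stable, oxidatively removable group on C12–O.

Step 6
Reactants: 6 C12 PMB ether
Product: 8 C10 tertiary allylic alcohol (C8=C9), via hydroxy selenide 7 (not isolated)
Conditions: (PhSe)2, NaBH4, EtOH, reflux; then H2O2, THF, 0 °C to rt
Reagents that add atoms: none
Why: Selenide opens the epoxide by trans-diaxial SN2 attack at the secondary carbon C9, and after oxidation the selenoxide syn-elimination can take hydrogen only from C8 because C10 is quaternary, which moves the alkene to C8=C9 and leaves the C10 carbinol configuration intact.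

Step 7
Reactants: 8 C10 tertiary allylic alcohol
Product: 9 C8–C9 epoxy alcohol (epoxide on the lower face)
Conditions: VO(acac)2 (cat.), t-BuOOH, CH2Cl2, rt
Reagents that add atoms: tert-butyl hydroperoxide, CC(C)(C)OO
Why: A second vanadium-catalysed hydroxyl-directed epoxidation, now from the pseudo-axial C10 hydroxyl, places the epoxide on the same face and so overrides the steric bias of the neighbouring C7 side chain.

Step 8
Reactants: 9 C8–C9 epoxy alcohol
Product: 10 cis-1,3-diol (C8–OH and C10–OH on the lower face)
Conditions: LiAlH4, THF, 0 °C to rt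
Reagents that add atoms: none
Why: Hydride opens the epoxide by SN2 attack in the trans-diaxial sense (Fürst–Plattner rule) at C9 of the half-chair that keeps the C7 side chain and C14 equatorial, which leaves an axial C8 hydroxyl cis to the C10 hydroxyl and to the side chain.

Step 9
Reactants: 10 cis-1,3-diol
Product: 11 C8,C10-acetonide C1 silyl ether
Conditions: 2,2-dimethoxypropane, PPTS (cat.), CH2Cl2, rt
Reagents that add atoms: 2,2-dimethoxypropane, COC(C)(C)OC
Why: Acid-catalysed transacetalisation closes the six-membered isopropylidene acetal across the two free, already 1,3-diaxial hydroxyls, the C1 oxygen being silylated.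

Step 10
Reactants: 11 acetonide silyl ether
Product: 12 acetonide C1 alcohol
Conditions: TBAF, THF, rt
Reagents that add atoms: none
Why: Fluoride-induced desilylation removes the only silyl group and leaves the acetonide and the PMB ether untouched.

Step 11
Reactants: 12 acetonide C1 alcohol
Product: 13 acetonide ketone (C1=O)
Conditions: Dess–Martin periodinane, NaHCO3, CH2Cl2, rt
Reagents that add atoms: none
Why: Dess–Martin oxidation converts the secondary alcohol to the ketone under buffered, non-epimerising conditions that spare the acid-labile acetonide.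

Step 12
Reactants: 14 propargyl alcohol
Product: 15 propargyl tert-butyldiphenylsilyl ether
Conditions: TBDPSCl, imidazole, CH2Cl2, rt
Reagents that add atoms: tert-butyldiphenylsilyl chloride, CC(C)(C)[Si](Cl)(c1ccccc1)c1ccccc1
Why: Imidazole-promoted O-silylation installs an acid-robust silyl ether on the future C15 oxygen.

Step 13
Reactants: 15 propargyl silyl ether
Product: 17 (E)-3-bromoallyl silyl ether, via alkenylzirconocene chloride 16 (not isolated)
Conditions: Cp2Zr(H)Cl, CH2Cl2, rt; then NBS, 0 °C
Reagents that add atoms: N-bromosuccinimide, O=C1CCC(=O)N1Br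
Why: Hydrozirconation adds Zr–H syn with zirconium on the terminal carbon, and bromodemetalation with retention gives the E alkenyl bromide.

Step 14
Reactants: 13 acetonide ketone; 17 (E)-3-bromoallyl silyl ether
Product: 18 C6-alkenyl ketone (E alkene, alkenyl trans to the C7 side chain)
Conditions: LiHMDS, toluene, 0 °C; then 17, Pd2(dba)3 (cat.), P(t-Bu)3·HBF4 (cat.), rt; AcOH, −78 °C
Reagents that add atoms: none
Why: Palladium-catalysed α-alkenylation of a ketone enolate (enolate cross-coupling with an alkenyl bromide) can occur only at C6 because C10 is quaternary, retains the E geometry, and leaves an epimerisable C6 centre that settles with the alkenyl group equatorial and trans to the C7 side chain.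

Step 15
Reactants: 18 C6-alkenyl ketone; 19 ethynylmagnesium bromide
Product: 20 1-ethynyl-2-alkenylcyclohexanol acetonide (ethynyl axial and cis to the alkenyl group)
Conditions: CeCl3 (anhydrous), THF, −78 to 0 °C; aq NH4Cl
Reagents that add atoms: none
Why: Cerium-mediated 1,2-addition of the acetylide occurs axially from the face opposite the two axial acetonide oxygens, placing ethynyl cis to the equatorial C6 alkenyl group, and the low basicity of the cerium reagent suppresses enolisation of the α-alkenyl ketone.

Step 16
Reactants: 20 1-ethynyl-2-alkenylcyclohexanol acetonide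
Product: 23 (2Z,5Z)-cyclodeca-2,5-dienone acetonide, via potassium alkoxide 21 (not isolated), via potassium allenolate 22 (not isolated)
Conditions: KHMDS, 18-crown-6, THF, −20 °C to rt; then AcOH, −78 °C
Reagents that add atoms: none
Why: Deprotonation gives alkoxide 21, whose oxyanion weakens the allylic and propargylic C1–C6 bond so that a concerted [3,3] sigmatropic shift breaks C1–C6 and joins alkyne carbon C3 to alkene carbon C4, giving allenolate 22, which acetic acid protonates at C2 from the side of H3 to the 2Z enone. The closest known reaction type is the anionic oxy-Cope ring expansion of 1-alkynyl-2-vinylcyclohexanols to cyclodeca-2,5-dienones. The ten-membered carbocycle C1–C10 is not closed end to end but arises by four-atom expansion of the cyclohexane through the six-centre array C3–C2–C1–C6–C5–C4. The new C4 stereocentre is set by the E geometry of C4=C5 acting within the chair-like transition state that the acetonide-locked cyclohexane enforces: with ethynyl axial and alkenyl equatorial, C4 reaches C3 only in the rotamer that holds C7 syn to C4, so one face of C4 bonds and C5=C6 is born Z (the centre is R by CIP rules in 23 and becomes 4S in the target once C3 carries oxygen). The step needs the [3,3] shift to outrun loss of acetylide and base-induced migration of the skipped diene; the rigid chair, the crown-separated alkoxide at or below room temperature and the cold acidic quench of the allenolate should secure this.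

Step 17
Reactants: 23 (2Z,5Z)-cyclodeca-2,5-dienone acetonide
Product: 24 C12 allylic alcohol
Conditions: DDQ, CH2Cl2/pH 7 buffer, 0 °C
Reagents that add atoms: none
Why: Oxidative PMB cleavage by DDQ (benzylic hydride abstraction, then hydrolysis of the oxocarbenium ion) frees the primary allylic alcohol without touching the silyl ether or the acetonide.

Step 18
Reactants: 24 C12 allylic alcohol
Product: 25 C12 enal
Conditions: MnO2, CH2Cl2, rt
Reagents that add atoms: none
Why: Manganese dioxide is a neutral, allylic-selective oxidant that takes the primary allylic alcohol to the 2-substituted acrolein without base that could move the skipped diene.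

Step 19
Reactants: 25 C12 enal
Product: 26 C12 acrylic acid
Conditions: NaClO2, NaH2PO4, 2-methyl-2-butene, t-BuOH/H2O, 0 °C
Reagents that add atoms: sodium chlorite, [Na+].[O-]Cl=O
Why: Pinnick oxidation converts the enal to the acid under mildly acidic buffer, with 2-methyl-2-butene trapping hypochlorous acid so that the ring alkenes are spared.

Step 20
Reactants: 26 C12 acrylic acid
Product: 27 6,12-iodolactone (C5 iodide anti to the lactone oxygen)
Conditions: I2, NaHCO3, MeCN/H2O, 0 °C, dark
Reagents that add atoms: iodine, II
Why: In this iodolactonisation iodine activates the only electron-rich alkene (C5=C6) and the carboxylate closes the γ-lactone by 5-exo anti attack at C6; with H7 eclipsing the Z alkene to avoid allylic 1,3-strain, the carboxylate can reach C6 only from the face that gives the trans ring fusion (H6 anti to H7).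

Step 21
Reactants: 27 6,12-iodolactone
Product: 28 α-methylene lactone acetonide (C5 H2)
Conditions: Bu3SnH, Et3B (cat.), air, toluene, 0 °C to rt
Reagents that add atoms: none
Why: Radical-chain deiodination with tin hydride replaces the C5 iodide by hydrogen, iodine abstraction being far faster than stannyl radical addition to the enone or the methylene lactone.

Step 22
Reactants: 28 α-methylene lactone acetonide
Product: 29 C8,C10-diol (α′-hydroxy enone)
Conditions: AcOH, THF, H2O, 40 °C
Reagents that add atoms: none
Why: Acid-catalysed acetal hydrolysis frees the C8 and C10 hydroxyls under conditions that the silyl ether, the lactone and the enone tolerate.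

Step 23
Reactants: 29 C8,C10-diol
Product: 30 3(2H)-furanone C8 alcohol
Conditions: PdCl2(MeCN)2 (cat.), CuCl (cat.), O2 (1 atm), Na2HPO4, DME, 50 °C
Reagents that add atoms: none
Why: In this Wacker-type palladium(II)-catalysed oxidative cyclisation of an α′-hydroxy enone the C10 hydroxyl adds to palladium-activated C3 (5-endo) and β-hydride elimination restores C2=C3, giving the furanone, while the electron-poor methylene lactone is not activated.

Step 24
Reactants: 30 3(2H)-furanone C8 alcohol; 31 angelic acid
Product: 32 C8 angelate silyl ether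
Conditions: 2,4,6-trichlorobenzoyl chloride, Et3N, toluene, rt; then 30, 80 °C
Reagents that add atoms: none
Why: Yamaguchi esterification through the mixed anhydride acylates the only free hydroxyl with retention at C8 and, run without a nucleophilic catalyst, should not isomerise the Z angelate to the tiglate.

Step 25
Reactants: 32 C8 angelate silyl ether
Product: 33 target compound
Conditions: HF·pyridine, pyridine, THF, 0 °C to rt
Reagents that add atoms: none
Why: Buffered fluoride desilylation removes the silyl ether from the C15 oxygen without opening the lactone, cleaving the angelate or adding to the Michael acceptors.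

**Compound list**

1 | (R)-carvone | CC1=CC[C@H](CC1=O)C(C)=C | starting material
2 | (R)-10-chlorocarvone, (5R)-5-(3-chloroprop-1-en-2-yl)-2-methylcyclohex-2-en-1-one | CC1=CC[C@H](CC1=O)C(=C)CCl | intermediate
3 | chloro-cis-carveol, (1R,5R)-5-(3-chloroprop-1-en-2-yl)-2-methylcyclohex-2-en-1-ol (C1–OH cis to the C7 side chain) | CC1=CC[C@H](C[C@H]1O)C(=C)CCl | intermediate
4 | C9–C10 epoxy alcohol (epoxide and C1–OH on the lower face) | C[C@]12O[C@H]1C[C@H](C[C@H]2O)C(=C)CCl | intermediate
5 | C1 TBS ether of 4 | C[C@]12O[C@H]1C[C@H](C[C@H]2O[Si](C)(C)C(C)(C)C)C(=C)CCl | intermediate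
6 | C12 PMB ether (epoxide, C1–OTBS) | C[C@]12O[C@H]1C[C@H](C[C@H]2O[Si](C)(C)C(C)(C)C)C(=C)COCc3ccc(OC)cc3 | intermediate
7 | hydroxy selenide (C9–SePh upper face, C10–OH lower face) | C[C@]1(O)[C@H]([Se]c2ccccc2)C[C@H](C[C@H]1O[Si](C)(C)C(C)(C)C)C(=C)COCc3ccc(OC)cc3 | intermediate
8 | C10 tertiary allylic alcohol (C8=C9; C10–OH and C1–OTBS lower face) | C[C@]1(O)C=C[C@H](C[C@H]1O[Si](C)(C)C(C)(C)C)C(=C)COCc2ccc(OC)cc2 | intermediate
9 | C8–C9 epoxy alcohol (epoxide cis to C10–OH, lower face) | C[C@]1(O)[C@H]2O[C@H]2[C@H](C[C@H]1O[Si](C)(C)C(C)(C)C)C(=C)COCc3ccc(OC)cc3 | intermediate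
10 | cis-1,3-diol (C8–OH, C10–OH, C1–OTBS and C7 side chain all on the lower face; C14 upper) | C[C@]1(O)C[C@@H](O)[C@H](C[C@H]1O[Si](C)(C)C(C)(C)C)C(=C)COCc2ccc(OC)cc2 | intermediate
11 | C8,C10-acetonide C1 TBS ether | CC(C)(C)[Si](C)(C)O[C@@H]1C[C@H](C(=C)COCc2ccc(OC)cc2)[C@H]3C[C@]1(C)OC(C)(C)O3 | intermediate
12 | C8,C10-acetonide C1 alcohol | O[C@@H]1C[C@H](C(=C)COCc2ccc(OC)cc2)[C@H]3C[C@]1(C)OC(C)(C)O3 | intermediate
13 | C8,C10-acetonide ketone (C1=O, C12–OPMB) | O=C1C[C@H](C(=C)COCc2ccc(OC)cc2)[C@H]3C[C@]1(C)OC(C)(C)O3 | intermediate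
14 | propargyl alcohol | C#CCO | starting material
15 | tert-butyl(diphenyl)(prop-2-yn-1-yloxy)silane | C#CCO[Si](c1ccccc1)(c1ccccc1)C(C)(C)C | intermediate
16 | (E)-alkenylzirconocene chloride (cyclopentadienyl rings drawn σ-bound) | Cl[Zr](/C=C/CO[Si](c1ccccc1)(c1ccccc1)C(C)(C)C)(C1C=CC=C1)C1C=CC=C1 | intermediate
17 | (E)-(3-bromoallyloxy)(tert-butyl)diphenylsilane | Br/C=C/CO[Si](c1ccccc1)(c1ccccc1)C(C)(C)C | intermediate
18 | C6-alkenyl ketone (E-CH=CH–CH2OTBDPS on C6, upper face, trans to the C7 side chain) | O=C1[C@@H](/C=C/CO[Si](c2ccccc2)(c2ccccc2)C(C)(C)C)[C@H](C(=C)COCc2ccc(OC)cc2)[C@H]3C[C@]1(C)OC(C)(C)O3 | intermediate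
19 | ethynylmagnesium bromide | C#C[Mg]Br | starting material
20 | 1-ethynyl-2-alkenylcyclohexanol acetonide (ethynyl upper/axial, C1–OH lower, alkenyl upper/equatorial) | C#C[C@@]1(O)[C@@H](/C=C/CO[Si](c2ccccc2)(c2ccccc2)C(C)(C)C)[C@H](C(=C)COCc2ccc(OC)cc2)[C@H]3C[C@]1(C)OC(C)(C)O3 | intermediate
21 | potassium alkoxide of 20 | [K+].C#C[C@@]1([O-])[C@@H](/C=C/CO[Si](c2ccccc2)(c2ccccc2)C(C)(C)C)[C@H](C(=C)COCc2ccc(OC)cc2)[C@H]3C[C@]1(C)OC(C)(C)O3 | intermediate
22 | ten-membered potassium allenolate (C1(O–)=C2=C3, 5Z) | [K+].C=C(COCc1ccc(OC)cc1)[C@H]2/C=C\[C@@H](CO[Si](c3ccccc3)(c3ccccc3)C(C)(C)C)C=C=C([O-])[C@]4(C)C[C@H]2OC(C)(C)O4 | intermediate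
23 | (2Z,5Z)-cyclodeca-2,5-dienone acetonide (C4 bearing CH2OTBDPS, C7 bearing the PMB-oxymethylvinyl group) | C=C(COCc1ccc(OC)cc1)[C@H]2/C=C\[C@@H](CO[Si](c3ccccc3)(c3ccccc3)C(C)(C)C)/C=C\C(=O)[C@]4(C)C[C@H]2OC(C)(C)O4 | intermediate
24 | C12 allylic alcohol | C=C(CO)[C@H]2/C=C\[C@@H](CO[Si](c3ccccc3)(c3ccccc3)C(C)(C)C)/C=C\C(=O)[C@]4(C)C[C@H]2OC(C)(C)O4 | intermediate
25 | C12 enal | C=C(C=O)[C@H]2/C=C\[C@@H](CO[Si](c3ccccc3)(c3ccccc3)C(C)(C)C)/C=C\C(=O)[C@]4(C)C[C@H]2OC(C)(C)O4 | intermediate
26 | C12 acrylic acid | C=C(C(=O)O)[C@H]2/C=C\[C@@H](CO[Si](c3ccccc3)(c3ccccc3)C(C)(C)C)/C=C\C(=O)[C@]4(C)C[C@H]2OC(C)(C)O4 | intermediate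
27 | 6,12-iodolactone (trans-fused, C5–I anti to O6) | C=C1C(=O)O[C@@H]2[C@@H](I)[C@@H](CO[Si](c4ccccc4)(c4ccccc4)C(C)(C)C)/C=C\C(=O)[C@]3(C)C[C@@H](OC(C)(C)O3)[C@@H]12 | intermediate
28 | α-methylene-γ-lactone acetonide (2Z enone) | C=C1C(=O)O[C@@H]2C[C@@H](CO[Si](c4ccccc4)(c4ccccc4)C(C)(C)C)/C=C\C(=O)[C@]3(C)C[C@@H](OC(C)(C)O3)[C@@H]12 | intermediate
29 | C8,C10-diol (α′-hydroxy enone lactone) | C=C1C(=O)O[C@@H]2C[C@@H](CO[Si](c3ccccc3)(c3ccccc3)C(C)(C)C)/C=C\C(=O)[C@@](C)(O)C[C@@H](O)[C@@H]12 | intermediate
30 | 3(2H)-furanone C8 alcohol (C15–OTBDPS) | C=C1C(=O)O[C@@H]2C[C@@H](CO[Si](c4ccccc4)(c4ccccc4)C(C)(C)C)C3=CC(=O)[C@](C)(C[C@@H](O)[C@@H]12)O3 | intermediate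
31 | angelic acid, (Z)-2-methylbut-2-enoic acid | C/C=C(/C)C(=O)O | starting material
32 | C8 angelate C15 TBDPS ether | C=C1C(=O)O[C@@H]2C[C@@H](CO[Si](c4ccccc4)(c4ccccc4)C(C)(C)C)C3=CC(=O)[C@](C)(C[C@@H](OC(=O)/C(C)=C\C)[C@@H]12)O3 | intermediate
33 | CNP0108636.1 | C=C1C(=O)O[C@@H]2C[C@@H](CO)C3=CC(=O)[C@](C)(C[C@@H](OC(=O)/C(C)=C\C)[C@@H]12)O3 | target

**Count**
Total steps: 25. Longest linear sequence: 23 steps (steps 1–11 and 14–25, from (R)-carvone); steps 12–13 make the alkenyl bromide.

**Steps most likely to fail**

1. Step 16 (ring expansion). The alkoxide may fragment by loss of acetylide back to ketone 18, or the base may move the skipped diene into conjugation and erode C4 before the quench. The fallback is a neutral, thermal siloxy-Cope shift in place of the anionic one. It sets out from 20, which is silylated (TMSOTf, 2,6-lutidine) to the trimethylsilyl ether F1. Heating F1 in degassed toluene in a sealed tube (about 180 °C) should drive the same [3,3] shift through the same chair and give the ten-membered allenyl trimethylsilyl ether F2. Cold dilute HCl in THF protonates C2 and removes silicon, and the route is rejoined at 23.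

2. Step 14 (α-alkenylation). Cross-coupling of the hindered lithium enolate may be slow, a second alkenylation may intrude, or base may pull the β,γ-alkene into conjugation.

3. Step 23 (furanone closure). The 5-endo oxypalladation may be reluctant inside the medium ring, or palladium may be diverted to allylic positions and the other alkenes. The fallback closes the ring first and dehydrogenates afterwards. It sets out from 29: TsOH in CH2Cl2 should form the C10–O–C3 bond by acid-catalysed 5-endo oxa-Michael addition, giving the dihydrofuranone F3 (the C3 configuration is immaterial). PhSeCl in EtOAc selenenylates C2, the only enolisable position, to the α-phenylselanyl ketone F4. H2O2/pyridine then oxidises selenium and the selenoxide eliminates toward C3, rejoining the route at 30.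

**Further compounds**
F1 | step 16 | trimethylsilyl ether of 20 | C#C[C@@]1(O[Si](C)(C)C)[C@@H](/C=C/CO[Si](c2ccccc2)(c2ccccc2)C(C)(C)C)[C@H](C(=C)COCc2ccc(OC)cc2)[C@H]3C[C@]1(C)OC(C)(C)O3
F2 | step 16 | ten-membered allenyl trimethylsilyl ether | C=C(COCc1ccc(OC)cc1)[C@H]2/C=C\[C@@H](CO[Si](c3ccccc3)(c3ccccc3)C(C)(C)C)C=C=C(O[Si](C)(C)C)[C@]4(C)C[C@H]2OC(C)(C)O4
F3 | step 23 | dihydrofuranone (C3 sp3, C2 H2) | C=C1C(=O)O[C@@H]2C[C@@H](CO[Si](c4ccccc4)(c4ccccc4)C(C)(C)C)C3CC(=O)[C@](C)(C[C@@H](O)[C@@H]12)O3
F4 | step 23 | C2 phenylselanyl dihydrofuranone | C=C1C(=O)O[C@@H]2C[C@@H](CO[Si](c4ccccc4)(c4ccccc4)C(C)(C)C)C3C([Se]c5ccccc5)C(=O)[C@](C)(C[C@@H](O)[C@@H]12)O3
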